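Readings and results are simulated with made-up constants.

The amounts first: G was charged at 0.100 of the X, and D in micromolar traces.

| setting | Thursday's | Monday's | flask |
|---|---|---|---|
| X | 0.12 M | 0.12 M | 0.12 M |
| G | 0.012 M | 0.012 M | 0.0120 M |
| D | 2.6 µM | 1.3 µM | 2.6 µM |
| temperature | 37 °C | 22 °C | 37 °C |
| remark | the very flask that is asked about, followed so far | run made earlier |  |
| time |  |  | 6.0 h |

- Thursday's (time / h: Z / %, X / %): 0.417: 1.6, 73.9; 0.667: 4.1, 63.4; 1.00: 8.2, 50.9; 2.00: 23.5, 20.5; 3.00: 31.3, 5.7; 5.00: 37.3, 0.1
- Monday's (time / h: Z / %, X / %): 0.833: 0.3, 87.2; 3.00: 1.7, 73.3; 4.00: 3.0, 66.7; 6.00: 7.8, 55.6; 10.0: 16.5, 35.2; 12.0: 21.2, 27.2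

(scatter of a reading: 0.5 percentage points)

- delta: at 6.0 h add D, 50.0% of the amount charged, then wait 12 h
- epsilon: at 6.0 h take out 90% of the Z then present, then wait 12 h
- alpha: change nothing and wait 12 h more
- theta: at 6.0 h raise the temperature by 10 K, then wait 12 h

- Z that was removed still counts
- additions bring no volume worth counting

1. Z, in percent of the X first charged, at 6.0 h
2. the option that brings most further Z ("none" if no option brings more than 2 percentage points) (delta / epsilon / alpha / theta / none)
3. Z present, with what was taken out counted in, in percent of the X first charged, after delta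
4. Z present, with what was taken out counted in, in percent of the X first charged, after theta

Two of Thursday's readings did not seem to go together: at 5.00 h X was down to 0.1% of the charge, yet Z stood at just 37.3%. I followed one molecule of X to clear this up. I assumed that G took X one for one, so its share was 0.100 of the charge and 0.900 went on to a second fork, Z or some unseen product.

I called the selectivity at that fork p, the Z gained per X lost past G. Over Thursday's run this gave 0.415. As read from Thursday's readings, with their scatter, the chance grew along that run, from 0.328 between 0.667 h and 1.00 h to 0.676 between 2.00 h and 5.00 h. So I read the missing Z as X lost at the fork, at a chance of Z that was lower early than late.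

I took further Z to come from X still there, and at the late chance the 0.1% read at 5.00 h, with a scatter of 0.5 percentage points, was worth 0.068 points, less than the margin of 2 points. I therefore reckoned Z at about 37.4% at 6.0 h, with no option worth taking. The forecast said 37.6%, 37.8% after delta, 37.8% after theta and best none, holding that “More D, removing Z, or heating has nothing left to convert”.

The flask gave 37.1%, 37.1% after delta, 37.1% after theta and best none.

    X → L (k = 0.430 h⁻¹, Ea = 99.0 kJ mol⁻¹)
    D → Q (k = 0.400 h⁻¹, Ea = 106 kJ mol⁻¹)
    X + G → J (k = 79.0 L mol⁻¹ h⁻¹, Ea = 63.0 kJ mol⁻¹)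
    X + Q → Z + Q, rate k4*[X]*[Q]/(1 + ([X]/Km4)) (0.0810 M, k = 5.70 × 10⁵ L mol⁻¹ h⁻¹, Ea = 52.0 kJ mol⁻¹)
    Q → E (k = 0.00480 h⁻¹, Ea = 202 kJ mol⁻¹)
    (constants at 37 °C)

At 0.821 h X in this flask went to L 1.9 times as fast as to Z, a chance of Z of 0.345, and at 6.00 h it held 0.050% of X, worth 0.034 points at the late chance, while alpha brought 0.038 points. In the neighbouring flask with 6.5 × 10⁻⁶ M of D, Z and L together held 90.0% of the charge at 6.00 h, and p stood at 0.563.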